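C4 of the upper unit is a diarylmethine carbon bonded to C4a of ring A and C6' of ring D, and it is cis to the C3 hydroxyl. Rear-side opening of a cis C3–C4 epoxide by ring A gives exactly this pair, so C4–C4a is cut and pyran ring C is opened to a cis-epoxy aryl ether.
The epoxide goes back to a Z-alkene and then to an alkyne. The alkyne is cut at C4–C6' (Sonogashira) into an aryl propargyl ether carrying C2 with rings A and B, and a 6'-bromo dihydroflavonol benzyl ether carrying rings D, E and F.
C2 comes from an enantioconvergent copper–pybox propargylic etherification. C2' and C3' come from a Juliá–Colonna chalcone epoxide that the ring D phenol closes to ring F.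
Ring F is formed first, in the lower fragment, and ring C last, in the key step. Ketone reduction then sets C4', and hydrogenolysis frees all hydroxyls.

Key step: step 13

Numbering: the upper unit is O1, C2, C3, C4, C4a–C8a (benzo ring A, catechol ring B, pyran ring C). The lower unit is primed (benzo ring D, catechol ring E, pyran ring F).
Assumption: the catalyst from CuOTf and 2,6-bis[(4R)-4-phenyl-4,5-dihydrooxazol-2-yl]pyridine, written (R,R)-Ph-pybox, is taken to give the (S)-ether 6. If the first run shows the opposite sense, the equally available (S,S)-ligand is used and nothing else changes.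
Remark: the residual minor enantiomers of 6 and 14 become diastereomers of 15 and can be removed there by chromatography or crystallisation.

Step 1
Reactants: 1 3,4-bis(benzyloxy)benzaldehyde; 2 ethynylmagnesium bromide
Product: 3 rac-1-[3,4-bis(benzyloxy)phenyl]prop-2-yn-1-ol
Conditions: HC≡CMgBr (0.5 M in THF), THF, 0 °C to rt; then H2O
Reagents that add atoms: none
Why: Grignard 1,2-addition of an alkynyl nucleophile to an aromatic aldehyde is dependable, and the new carbinol centre may be racemic because step 3 passes through a planar intermediate that erases it.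

Step 2
Reactants: 3 rac-1-[3,4-bis(benzyloxy)phenyl]prop-2-yn-1-ol
Product: 4 rac-1-[3,4-bis(benzyloxy)phenyl]prop-2-yn-1-yl acetate
Conditions: Ac2O, pyridine, 4-(dimethylamino)pyridine (cat), 0 °C
Reagents that add atoms: acetic anhydride, CC(=O)OC(C)=O
Why: Nucleophile-catalysed O-acetylation installs the leaving group needed for the propargylic substitution without touching the terminal alkyne or the benzyl ethers.

Step 3
Reactants: 4 rac-1-[3,4-bis(benzyloxy)phenyl]prop-2-yn-1-yl acetate; 5 3-(benzyloxy)phenol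
Product: 6 (S)-1-(benzyloxy)-3-({1-[3,4-bis(benzyloxy)phenyl]prop-2-yn-1-yl}oxy)benzene
Conditions: CuOTf·0.5C6H6 (5 mol %), (R,R)-Ph-pybox (10 mol %), i-Pr2NEt (1.2 equiv), CH2Cl2, −20 °C, slow addition of 4
Reagents that add atoms: none
Why: In this copper-catalysed enantioselective propargylic etherification the monovalent copper acetylide of 4 expels acetate to give a planar copper allenylidene, so both enantiomers of 4 converge, and the phenol oxygen of 5 adds to the γ-carbon on the face left open by the C2-symmetric pybox ligand, which sets C2 (S in 6, the same spatial arrangement as 2R in the target).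

Step 4
Reactants: 7 1-(5-bromo-2,4-dihydroxyphenyl)ethanone
Product: 8 1-[4-(benzyloxy)-5-bromo-2-hydroxyphenyl]ethanone
Conditions: BnBr (1.05 equiv), K2CO3, acetone, reflux
Reagents that add atoms: benzyl bromide, BrCc1ccccc1
Why: Williamson etherification takes place at the 4-hydroxyl only, since the 2-hydroxyl is tied up in a hydrogen bond to the acetyl oxygen and is much less acidic and nucleophilic.

Step 5
Reactants: 8 1-[4-(benzyloxy)-5-bromo-2-hydroxyphenyl]ethanone
Product: 9 1-[4-(benzyloxy)-5-bromo-2-(methoxymethoxy)phenyl]ethanone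
Conditions: NaH, DMF, 0 °C; then MeOCH2Cl, 0 °C to rt
Reagents that add atoms: chloromethyl methyl ether, COCCl
Why: Irreversible deprotonation breaks the chelate and the phenoxide is alkylated (Williamson type) to a methoxymethyl acetal that survives the basic aldol and epoxidation steps yet falls off in mild acid.

Step 6
Reactants: 9 1-[4-(benzyloxy)-5-bromo-2-(methoxymethoxy)phenyl]ethanone; 1 3,4-bis(benzyloxy)benzaldehyde
Product: 10 (E)-1-[4-(benzyloxy)-5-bromo-2-(methoxymethoxy)phenyl]-3-[3,4-bis(benzyloxy)phenyl]prop-2-en-1-one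
Conditions: KOH (aq), EtOH–THF, rt
Reagents that add atoms: none
Why: Claisen–Schmidt condensation of a methyl ketone with a non-enolisable aldehyde gives the E-enone under thermodynamic control, and the aryl bromide, acetal and benzyl ethers are inert to hydroxide.

Step 7
Reactants: 10 (E)-chalcone
Product: 11 [4-(benzyloxy)-5-bromo-2-(methoxymethoxy)phenyl]{(2R,3S)-3-[3,4-bis(benzyloxy)phenyl]oxiran-2-yl}methanone
Conditions: poly-L-leucine (immobilised), urea·H2O2, 1,8-diazabicyclo[5.4.0]undec-7-ene, THF, rt; recrystallisation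
Reagents that add atoms: urea–hydrogen peroxide, NC(N)=O.OO
Why: The Juliá–Colonna epoxidation (Weitz–Scheffer addition of hydroperoxide inside the helical peptide) is the standard asymmetric epoxidation of chalcones, and the L-polymer should deliver oxygen to the face that gives the (αR,βS)-trans-epoxide, which fixes C3' for good and Cβ provisionally.

Step 8
Reactants: 11 (αR,βS)-chalcone epoxide
Product: 13 (2R,3R)-7-(benzyloxy)-2-[3,4-bis(benzyloxy)phenyl]-6-bromo-3-hydroxychroman-4-one, via free-phenol epoxy ketone 12 (not isolated)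
Conditions: HCl (3 M aq), MeOH–THF, 50 °C
Reagents that add atoms: none
Why: Acid first cleaves the acetal and the liberated phenol then opens the protonated epoxide at the benzylic β-carbon in a 6-endo closure of ring F (epoxychalcone to dihydroflavonol cyclisation), with inversion giving 2'R while C3' keeps its oxygen, and the 2',3'-trans product is also the thermodynamic one, so any cationic leakage converges on it.

Step 9
Reactants: 13 (2R,3R)-7-(benzyloxy)-2-[3,4-bis(benzyloxy)phenyl]-6-bromo-3-hydroxychroman-4-one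
Product: 14 (2R,3R)-3,7-bis(benzyloxy)-2-[3,4-bis(benzyloxy)phenyl]-6-bromochroman-4-one
Conditions: BnOC(=NH)CCl3, CF3SO3H (10 mol %), CH2Cl2–cyclohexane, 0 °C to rt
Reagents that add atoms: benzyl 2,2,2-trichloroacetimidate, N=C(OCc1ccccc1)C(Cl)(Cl)Cl
Why: Acid-catalysed benzylation with the trichloroacetimidate avoids base altogether, so neither enolisation at C3' nor retro-oxa-Michael opening at C2' can scramble the dihydroflavonol.

Step 10
Reactants: 6 (S)-aryl propargyl ether; 14 (2R,3R)-6-bromochromanone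
Product: 15 (2R,3R)-3,7-bis(benzyloxy)-2-[3,4-bis(benzyloxy)phenyl]-6-{(3R)-3-[3-(benzyloxy)phenoxy]-3-[3,4-bis(benzyloxy)phenyl]prop-1-yn-1-yl}chroman-4-one
Conditions: Pd(PhCN)2Cl2 (3 mol %), [HP(t-Bu)3]BF4 (6 mol %), CuI (2 mol %), HN(i-Pr)2, dioxane, rt, degassed
Reagents that add atoms: none
Why: Sonogashira coupling with the bulky, electron-rich P(t-Bu)3 ligand lets zerovalent palladium insert into the donor-substituted aryl bromide at room temperature, which forms C4–C6' while sparing the base-sensitive propargylic C2–H and the chromanone stereocentres (the C2 descriptor becomes R only because the arylalkynyl group now outranks ring B).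

Step 11
Reactants: 15 alkyne
Product: 16 (2R,3R)-3,7-bis(benzyloxy)-2-[3,4-bis(benzyloxy)phenyl]-6-{(1Z,3S)-3-[3-(benzyloxy)phenoxy]-3-[3,4-bis(benzyloxy)phenyl]prop-1-en-1-yl}chroman-4-one
Conditions: H2 (1 atm), Pd/CaCO3 poisoned with Pb(OAc)2, quinoline, EtOAc, rt
Reagents that add atoms: none
Why: Lindlar semihydrogenation adds H2 syn to the adsorbed alkyne and stops at the Z-alkene, the lead- and quinoline-poisoned surface being too inactive to cleave benzyl or allylic aryl ethers.

Step 12
Reactants: 16 Z-alkene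
Product: 17 (2R,3R)-3,7-bis(benzyloxy)-2-[3,4-bis(benzyloxy)phenyl]-6-[(2S,3S)-3-{(R)-[3-(benzyloxy)phenoxy][3,4-bis(benzyloxy)phenyl]methyl}oxiran-2-yl]chroman-4-one (cis-epoxide; C2 R, C3 S, C4 S)
Conditions: dimethyldioxirane (acetone solution), CH2Cl2, −20 to 0 °C; volatiles removed cold, used without chromatography
Reagents that add atoms: dimethyldioxirane, CC1(C)OO1
Why: Dioxirane epoxidation is concerted (spiro transition state), so the Z geometry is copied into the cis-epoxide under neutral conditions that this acid-labile product tolerates, while allylic 1,3-strain holds the C2–H bond in the alkene plane and the oxidant should approach anti to the electron-withdrawing C2–O bond, as it does with glycals and other allylic ethers, which sets C3 and C4 erythro to C2.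

Step 13
Reactants: 17 cis-epoxy aryl ether
Product: 18 (2R,3R)-3,7-bis(benzyloxy)-2-[3,4-bis(benzyloxy)phenyl]-6-{(2R,3S,4R)-7-(benzyloxy)-2-[3,4-bis(benzyloxy)phenyl]-3-hydroxychroman-4-yl}chroman-4-one (upper unit 2,3-trans-3,4-cis)
Conditions: BF3·OEt2 (30 mol %), CH2Cl2 (0.005 M), −78 °C; Et3N quench at −78 °C
Reagents that add atoms: none
Why: BF3 binds the epoxide oxygen and stretches the C4–O bond, which is benzylic to ring D; the ring A carbon ortho to O1 and para to the 7-benzyloxy group attacks C4 from the rear, and proton loss from the arenium ion restores ring A and releases the C3 hydroxyl and the Lewis acid. The closest known reaction is the intramolecular Friedel–Crafts epoxy–arene cyclisation of 3-arylglycidyl aryl ethers to 4-arylchroman-3-ols, which runs with inversion at the benzylic carbon. Ring C (C4a, C8a, O1, C2, C3, C4) closes in the 6-endo-tet mode, the 5-exo alternative at C3 being disfavoured because C3 is not benzylic and sits next to the inductively withdrawing C2–O bond. C4 is the only new stereocentre and is controlled by the epoxide itself: anti attack on the cis-epoxide by a nucleophile that ends up inside the ring places ring D on the same face as the C3 hydroxyl (3,4-cis, 4R in 18), while C2 and C3 pass through untouched as 2,3-trans. Substitution has to outrun ionisation and a Meinwald hydride shift, which is secured by the C4' carbonyl (made more withdrawing by BF3 coordination) drawing the O1' and O7' lone pairs away from C4, by the tether that holds ring A behind C4, and by −78 °C in a non-polar solvent at high dilution. Attack must also occur para rather than ortho to the ring A benzyloxy group, which the crowded position between the two oxygens ensures.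

Step 14
Reactants: 18 protected dimer ketone
Product: 19 (2R,3S,4S)-3,7-bis(benzyloxy)-2-[3,4-bis(benzyloxy)phenyl]-6-{(2R,3S,4R)-7-(benzyloxy)-2-[3,4-bis(benzyloxy)phenyl]-3-hydroxychroman-4-yl}chroman-4-ol
Conditions: LiBH(s-Bu)3 (2.5 equiv), THF, −78 °C; then H2O
Reagents that add atoms: none
Why: In this bulky trialkylborohydride reduction the free C3 hydroxyl consumes one equivalent, after which hydride reaches the C4' carbonyl along the open equatorial trajectory of the half-chair with equatorial 2'-aryl and 3'-benzyloxy groups, pushing the new hydroxyl axial and thus cis to O3' (4'S), the opposite of what small hydrides give.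

Step 15
Reactants: 19 heptabenzyl ether diol
Product: 20 (2R,3S,4S)-2-(3,4-dihydroxyphenyl)-6-[(2R,3S,4S)-2-(3,4-dihydroxyphenyl)-3,7-dihydroxychroman-4-yl]chroman-3,4,7-triol (CNP0280090.1)
Conditions: H2 (1 atm), Pd(OH)2/C, THF–MeOH, rt, acid-free; filtration under argon, lyophilisation
Reagents that add atoms: none
Why: Catalytic hydrogenolysis should cleave all seven O-benzyl bonds under neutral conditions much faster than the ring C–O bonds or the secondary C4' hydroxyl, no stereocentre is touched, and the C4 descriptor changes from R to S only because ring A outranks ring D once O7' carries hydrogen.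

Compound list
1 | 3,4-bis(benzyloxy)benzaldehyde | O=Cc1ccc(OCc2ccccc2)c(OCc2ccccc2)c1 | starting material
2 | ethynylmagnesium bromide | C#C[Mg]Br | starting material
3 | rac-1-[3,4-bis(benzyloxy)phenyl]prop-2-yn-1-ol | OC(C#C)c1ccc(OCc2ccccc2)c(OCc2ccccc2)c1 | intermediate
4 | rac-1-[3,4-bis(benzyloxy)phenyl]prop-2-yn-1-yl acetate | CC(=O)OC(C#C)c1ccc(OCc2ccccc2)c(OCc2ccccc2)c1 | intermediate
5 | 3-(benzyloxy)phenol | Oc1cccc(OCc2ccccc2)c1 | starting material
6 | (S)-1-(benzyloxy)-3-({1-[3,4-bis(benzyloxy)phenyl]prop-2-yn-1-yl}oxy)benzene | C(c9ccccc9)Oc1cccc(c1)O[C@H](c1ccc(OCc9ccccc9)c(OCc9ccccc9)c1)C#C | intermediate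
7 | 1-(5-bromo-2,4-dihydroxyphenyl)ethanone | CC(=O)c1cc(Br)c(O)cc1O | starting material
8 | 1-[4-(benzyloxy)-5-bromo-2-hydroxyphenyl]ethanone | CC(=O)c1cc(Br)c(OCc2ccccc2)cc1O | intermediate
9 | 1-[4-(benzyloxy)-5-bromo-2-(methoxymethoxy)phenyl]ethanone | CC(=O)c1cc(Br)c(OCc2ccccc2)cc1OCOC | intermediate
10 | (E)-1-[4-(benzyloxy)-5-bromo-2-(methoxymethoxy)phenyl]-3-[3,4-bis(benzyloxy)phenyl]prop-2-en-1-one | O=C(/C=C/c1ccc(OCc9ccccc9)c(OCc9ccccc9)c1)c1cc(Br)c(OCc9ccccc9)cc1OCOC | intermediate
11 | [4-(benzyloxy)-5-bromo-2-(methoxymethoxy)phenyl]{(2R,3S)-3-[3,4-bis(benzyloxy)phenyl]oxiran-2-yl}methanone | O=C(c1cc(Br)c(OCc9ccccc9)cc1OCOC)[C@@H]3O[C@H]3c1ccc(OCc9ccccc9)c(OCc9ccccc9)c1 | intermediate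
12 | [4-(benzyloxy)-5-bromo-2-hydroxyphenyl]{(2R,3S)-3-[3,4-bis(benzyloxy)phenyl]oxiran-2-yl}methanone | O=C(c1cc(Br)c(OCc9ccccc9)cc1O)[C@@H]3O[C@H]3c1ccc(OCc9ccccc9)c(OCc9ccccc9)c1 | intermediate
13 | (2R,3R)-7-(benzyloxy)-2-[3,4-bis(benzyloxy)phenyl]-6-bromo-3-hydroxychroman-4-one | Brc1cc2c(cc1OCc9ccccc9)O[C@H](c1ccc(OCc9ccccc9)c(OCc9ccccc9)c1)[C@@H](O)C2=O | intermediate
14 | (2R,3R)-3,7-bis(benzyloxy)-2-[3,4-bis(benzyloxy)phenyl]-6-bromochroman-4-one | Brc1cc2c(cc1OCc9ccccc9)O[C@H](c1ccc(OCc9ccccc9)c(OCc9ccccc9)c1)[C@@H](OCc9ccccc9)C2=O | intermediate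
15 | alkyne joining C2 (R) through C3≡C4 to C6' of the (2'R,3'R)-chromanone | C(c9ccccc9)Oc1cccc(c1)O[C@H](c1ccc(OCc9ccccc9)c(OCc9ccccc9)c1)C#Cc1cc2c(cc1OCc9ccccc9)O[C@H](c1ccc(OCc9ccccc9)c(OCc9ccccc9)c1)[C@@H](OCc9ccccc9)C2=O | intermediate
16 | Z-alkene (C2 S, C3=C4 Z, 2'R,3'R) | C(c9ccccc9)Oc1cccc(c1)O[C@H](c1ccc(OCc9ccccc9)c(OCc9ccccc9)c1)/C=C\c1cc2c(cc1OCc9ccccc9)O[C@H](c1ccc(OCc9ccccc9)c(OCc9ccccc9)c1)[C@@H](OCc9ccccc9)C2=O | intermediate
17 | cis-epoxy aryl ether (C2 R, C3 S, C4 S, 2'R,3'R), key-step precursor | C(c9ccccc9)Oc1cccc(c1)O[C@H](c1ccc(OCc9ccccc9)c(OCc9ccccc9)c1)[C@@H](O3)[C@@H]3c1cc2c(cc1OCc9ccccc9)O[C@H](c1ccc(OCc9ccccc9)c(OCc9ccccc9)c1)[C@@H](OCc9ccccc9)C2=O | intermediate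
18 | protected dimer with free C3 hydroxyl and C4' ketone (2R,3S,4R; 2'R,3'R), key-step product | C(c9ccccc9)Oc1ccc2c(c1)O[C@H](c1ccc(OCc9ccccc9)c(OCc9ccccc9)c1)[C@@H](O)[C@H]2c1cc2c(cc1OCc9ccccc9)O[C@H](c1ccc(OCc9ccccc9)c(OCc9ccccc9)c1)[C@@H](OCc9ccccc9)C2=O | intermediate
19 | heptabenzyl ether with 3',4'-cis C4' alcohol (2R,3S,4R; 2'R,3'S,4'S) | C(c9ccccc9)Oc1ccc2c(c1)O[C@H](c1ccc(OCc9ccccc9)c(OCc9ccccc9)c1)[C@@H](O)[C@H]2c1cc2c(cc1OCc9ccccc9)O[C@H](c1ccc(OCc9ccccc9)c(OCc9ccccc9)c1)[C@@H](OCc9ccccc9)[C@H]2O | intermediate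
20 | (2R,3S,4S)-2-(3,4-dihydroxyphenyl)-6-[(2R,3S,4S)-2-(3,4-dihydroxyphenyl)-3,7-dihydroxychroman-4-yl]chroman-3,4,7-triol | Oc1ccc2c(c1)O[C@H](c1ccc(O)c(O)c1)[C@@H](O)[C@H]2c1cc2c(cc1O)O[C@H](c1ccc(O)c(O)c1)[C@@H](O)[C@H]2O | target

Total step count: 15.
Longest linear sequence: 12 steps, from 7 through steps 4–15 to 20. The upper fragment 6 takes 3 steps from 1.

Steps most likely to fail

Step 13. The C4–O bond may ionise before ring A arrives, so that the invertive course is lost and closure drifts towards the 3,4-trans series. A 1,2-hydride shift from C3 may also outrun arylation.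
- The fallback sets out from 15 and comes back at 18. It makes the C4–C4a bond on the alkyne instead of on the epoxide.
- (Ph3P)AuNTf2 (monovalent gold) in CH2Cl2 should bring about the known 6-endo-dig hydroarylation of the aryl propargyl ether, again para to the ring A benzyloxy group. This gives the 4-aryl-2H-chromene F1 with C2 untouched.
- Dimethyldioxirane at low temperature should epoxidise C3=C4 on the face away from ring B, as is usual for flav-3-enes, to give the chromene 3,4-epoxide F2.
- Without storage, F2 is treated with Et3SiH and BF3·OEt2 at −78 °C. In this ionic reductive opening of a tertiary benzylic epoxide, hydride is delivered to C4 anti to the departing oxygen. H4 then lies trans and ring D cis to the C3 hydroxyl, which is 18.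

Step 12. Facial selectivity may be poor, because the two alkene faces differ only by an aryloxy group against an aryl group at C2. Oxidant could also be lost to the electron-rich rings.
- A minor epoxide diastereomer would be carried into step 13 and removed at 18 as the all-cis isomer.
- The fallback sets out from 3 and 14 and comes back at 17. It replaces undirected delivery by hydroxyl-directed delivery followed by inversion.
- rac-3 is resolved with immobilised Candida antarctica lipase B and vinyl acetate. By the usual enantiopreference of this lipase for secondary alcohols, this should give the (R)-acetate F3 and leave the (S)-alcohol F4. Once acetylated, F4 can still feed the enantioconvergent step 3.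
- K2CO3 in MeOH converts F3 into the (R)-propargylic alcohol F5.
- Sonogashira coupling of F5 with 14 under the conditions of step 10 gives the aryl alkynyl carbinol F6. Semihydrogenation as in step 11 gives the Z-allylic alcohol F7.
- 3-Chloroperbenzoic acid buffered with Na2HPO4 in CH2Cl2 at 0 °C then epoxidises syn to the hydrogen-bonding hydroxyl in the conformer enforced by allylic 1,3-strain. This is the well-established threo selectivity of Z-allylic alcohols, and it gives the threo epoxy alcohol F8, whose C3 and C4 are those of 17.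
- Mitsunobu etherification of F8 with 5 (PPh3, diisopropyl azodicarboxylate, toluene, 0 °C) inverts C2 and delivers 17.

Step 3. The electron-rich ring of 5 may undergo C-alkylation in competition with O-alkylation. Uncatalysed ionisation of the donor-substituted propargylic acetate may erode the enantiomeric purity.
- The fallback sets out from 1 and comes back at 6. It sets the carbinol centre by asymmetric alkynylation and forms the C2–O bond by invertive substitution.
- Aldehyde 1 is treated with ethynyltrimethylsilane, Me2Zn and the matching antipode of 2,6-bis{[2-(hydroxydiphenylmethyl)pyrrolidin-1-yl]methyl}-4-methylphenol (dinuclear zinc catalysis) in toluene. This gives the silylated propargylic alcohol F9.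
- Mitsunobu reaction of F9 with 5 (PPh3, diisopropyl azodicarboxylate, toluene, −20 °C) inverts the carbinol carbon to give the silylated aryl propargyl ether F10.
- K2CO3 in MeOH removes the silyl group and gives 6.

Further compounds
F1 | step 13 | (2R,3R)-3,7-bis(benzyloxy)-2-[3,4-bis(benzyloxy)phenyl]-6-{(2S)-7-(benzyloxy)-2-[3,4-bis(benzyloxy)phenyl]-2H-chromen-4-yl}chroman-4-one | C(c9ccccc9)Oc1ccc2c(c1)O[C@H](c1ccc(OCc9ccccc9)c(OCc9ccccc9)c1)C=C2c1cc2c(cc1OCc9ccccc9)O[C@H](c1ccc(OCc9ccccc9)c(OCc9ccccc9)c1)[C@@H](OCc9ccccc9)C2=O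
F2 | step 13 | 3,4-epoxide of F1 with the oxygen trans to ring B (2R,3R,4R in flavan numbering) | C(c9ccccc9)Oc1ccc2c(c1)O[C@H](c1ccc(OCc9ccccc9)c(OCc9ccccc9)c1)[C@H]3O[C@@]23c1cc2c(cc1OCc9ccccc9)O[C@H](c1ccc(OCc9ccccc9)c(OCc9ccccc9)c1)[C@@H](OCc9ccccc9)C2=O
F3 | step 12 | (R)-1-[3,4-bis(benzyloxy)phenyl]prop-2-yn-1-yl acetate | CC(=O)O[C@@H](c1ccc(OCc9ccccc9)c(OCc9ccccc9)c1)C#C
F4 | step 12 | (S)-1-[3,4-bis(benzyloxy)phenyl]prop-2-yn-1-ol | O[C@H](c1ccc(OCc9ccccc9)c(OCc9ccccc9)c1)C#C
F5 | step 12 | (R)-1-[3,4-bis(benzyloxy)phenyl]prop-2-yn-1-ol | O[C@@H](c1ccc(OCc9ccccc9)c(OCc9ccccc9)c1)C#C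
F6 | step 12 | (2R,3R)-3,7-bis(benzyloxy)-2-[3,4-bis(benzyloxy)phenyl]-6-{(3S)-3-[3,4-bis(benzyloxy)phenyl]-3-hydroxyprop-1-yn-1-yl}chroman-4-one | O[C@@H](c1ccc(OCc9ccccc9)c(OCc9ccccc9)c1)C#Cc1cc2c(cc1OCc9ccccc9)O[C@H](c1ccc(OCc9ccccc9)c(OCc9ccccc9)c1)[C@@H](OCc9ccccc9)C2=O
F7 | step 12 | (2R,3R)-3,7-bis(benzyloxy)-2-[3,4-bis(benzyloxy)phenyl]-6-{(1Z,3R)-3-[3,4-bis(benzyloxy)phenyl]-3-hydroxyprop-1-en-1-yl}chroman-4-one | O[C@@H](c1ccc(OCc9ccccc9)c(OCc9ccccc9)c1)/C=C\c1cc2c(cc1OCc9ccccc9)O[C@H](c1ccc(OCc9ccccc9)c(OCc9ccccc9)c1)[C@@H](OCc9ccccc9)C2=O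
F8 | step 12 | (2R,3R)-3,7-bis(benzyloxy)-2-[3,4-bis(benzyloxy)phenyl]-6-[(2S,3R)-3-{(S)-[3,4-bis(benzyloxy)phenyl](hydroxy)methyl}oxiran-2-yl]chroman-4-one (threo, cis-epoxide) | O[C@@H](c1ccc(OCc9ccccc9)c(OCc9ccccc9)c1)[C@@H](O3)[C@@H]3c1cc2c(cc1OCc9ccccc9)O[C@H](c1ccc(OCc9ccccc9)c(OCc9ccccc9)c1)[C@@H](OCc9ccccc9)C2=O
F9 | step 3 | (S)-1-[3,4-bis(benzyloxy)phenyl]-3-(trimethylsilyl)prop-2-yn-1-ol | O[C@@H](c1ccc(OCc9ccccc9)c(OCc9ccccc9)c1)C#C[Si](C)(C)C
F10 | step 3 | (R)-{3-[3-(benzyloxy)phenoxy]-3-[3,4-bis(benzyloxy)phenyl]prop-1-yn-1-yl}trimethylsilane | C(c9ccccc9)Oc1cccc(c1)O[C@H](c1ccc(OCc9ccccc9)c(OCc9ccccc9)c1)C#C[Si](C)(C)C
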